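The route rests on opening two bonds of the cis-fused bicycle at once: C8'–C9' of the lactone ring and O–C7' of the tetrahydrofuran ring. The feature used is that the carbonyl carbon C9' has C8' as its only carbon neighbour and hangs on the C7 oxygen, while the aryl-bearing C7' is attached to the same C8'; C8' and C7' are therefore read as the two ends of an E-styrene. In one Lewis acid operation an O7-bound formate-level cation bonds to C8' and the C9 oxygen quenches C7', closing both rings and fixing C8' and C7'. The precursor is acyclic: a syn-aldol-derived diol with a dimethoxymethyl ether on O7, a TBS ether on O9 and benzylated phenols.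

Key step: step 7

Numbering used:
- C9' is the lactone carbonyl.
- C7 is the lactone carbinol carbon bearing the trihydroxyphenyl ring.
- C8 and C8' are the ring-fusion carbons, with C8' next to C9'.
- C9 is the ether CH2, and C7' is the ether CH bearing the catechol ring.
- O7 and O9 are the oxygens on C7 and C9.

The target is 7S,8R,7'S,8'S, which is (3S,3aR,6S,6aS) in furo[3,4-c]furan-1-one numbering. It is cis-fused and both aryl groups lie on the convex face.

Assumption: 1, 2, 5, 8 and 14 are purchased. The C9' centre of 19 and 20 is left undefined because step 9 removes it.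

Step 1
Reactants: 1 3,4-bis(benzyloxy)benzaldehyde; 2 (2-carboxyethyl)triphenylphosphonium bromide
Product: 4 (E)-4-[3,4-bis(benzyloxy)phenyl]but-3-enoic acid, via ylide carboxylate 3 (not isolated)
Conditions: NaN(SiMe3)2 (2.5 equiv) added to 1 + 2, THF, −78 °C → rt; 1 M HCl; recrystallisation
Reagents that add atoms: NaN(SiMe3)2, C[Si](C)(C)[N-][Si](C)(C)C.[Na+] (only the sodium ion of 3; nothing in 4)
Why: Wittig olefination, in which ylides that carry a carboxylate are known to give mainly the E alkene with aromatic aldehydes, adding base to the mixture keeps the fragile ylide short-lived, and crystallisation of the acid should remove residual Z isomer.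

Step 2
Reactants: 4 (E)-4-[3,4-bis(benzyloxy)phenyl]but-3-enoic acid; 5 (S)-4-benzyl-2-oxazolidinone
Product: 7 (S)-4-benzyl-3-{(E)-4-[3,4-bis(benzyloxy)phenyl]but-3-enoyl}oxazolidin-2-one, via mixed pivalic anhydride 6 (not isolated)
Conditions: PivCl, Et3N, THF, −20 → 0 °C; then LiCl, 5, 0 °C → rt
Reagents that add atoms: pivaloyl chloride, CC(C)(C)C(=O)Cl (only the pivaloyl group of 6; nothing in 7)
Why: N-acylation through a mixed anhydride with LiCl activation, which needs only Et3N so that the β,γ-alkene should not slip into conjugation, while the tert-butyl group steers attack to the desired carbonyl.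

Step 3
Reactants: 7 (S)-4-benzyl-3-{(E)-4-[3,4-bis(benzyloxy)phenyl]but-3-enoyl}oxazolidin-2-one; 8 3,4,5-tris(benzyloxy)benzaldehyde
Product: 11 syn-aldol imide (2S,3S in the acyl chain = C8,C7), via boron dienolate 9 (not isolated), via boron aldolate 10 (not isolated)
Conditions: n-Bu2BOTf, Et3N, CH2Cl2, −78 → 0 °C; 8, −78 → 0 °C; pH 7 buffer, MeOH, 30% H2O2, 0 °C
Reagents that add atoms: n-Bu2BOTf, CCCCB(CCCC)OS(=O)(=O)C(F)(F)F (only the dibutylboryl group of 9 and 10; nothing in 11)
Why: Evans boron syn-aldol, in which soft enolisation gives the Z(O)-dienolate, this reacts at its α-carbon through a chair Zimmerman–Traxler transition state on the face remote from the benzyl group of the (S)-auxiliary, and C8 and C7 are thereby set together as the syn (2S,3S) pair known for aromatic aldehydes.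

Step 4
Reactants: 11 syn-aldol imide
Product: 12 (1S,2R,3E)-4-[3,4-bis(benzyloxy)phenyl]-2-(hydroxymethyl)-1-[3,4,5-tris(benzyloxy)phenyl]but-3-en-1-ol (7S,8R diol)
Conditions: LiBH4, MeOH (1 equiv), Et2O/THF, 0 °C; water
Reagents that add atoms: none
Why: Reductive removal of the auxiliary by LiBH4 turns the exocyclic imide carbonyl into C9H2OH without touching the styrene, the benzyl ethers or either stereocentre (the C8 descriptor changes from S to R only because the CIP ranking changes), and 5 is recovered.

Step 5
Reactants: 12 7S,8R diol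
Product: 13 C9 tert-butyldimethylsilyl ether of 12 (C7 hydroxyl free)
Conditions: TBSCl (1.05 equiv), imidazole, CH2Cl2, 0 °C
Reagents that add atoms: TBSCl, CC(C)(C)[Si](C)(C)Cl
Why: Silyl ether formation under steric control, since the primary C9 hydroxyl reacts far faster with one equivalent of TBSCl than the hindered secondary benzylic C7 hydroxyl.

Step 6
Reactants: 13 C9 TBS ether; 14 trimethyl orthoformate
Product: 15 C7 dimethoxymethyl ether and C9 TBS ether of the styrenyl diol (7S,8R)
Conditions: 14 (solvent), PPTS (5 mol %), 4 Å MS, rt, MeOH stripped under reduced pressure; Et3N; high vacuum; short plug of basic alumina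
Reagents that add atoms: none
Why: Acid-catalysed orthoester exchange, in which the only free hydroxyl replaces one methoxy group of 14, the equilibrium is pulled by excess 14 and removal of methanol, the C7–O bond is never broken so C7 keeps its configuration, and the silyl group on O9 blocks the otherwise preferred cyclic 1,3-dioxane orthoformate.

Step 7
Reactants: 15 C7 dimethoxymethyl ether and C9 TBS ether of the styrenyl diol
Product: 19 bicyclic methyl lactol ether (7S,8R,7'S,8'S; anomeric mixture at C9'), via dialkoxycarbenium triflate 16 (not isolated), via C7' benzylic cation 17 (not isolated), via silyloxonium triflate 18 (not isolated)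
Conditions: TMSOTf (0.2 equiv), 2,6-di-tert-butyl-4-methylpyridine (0.05 equiv), 4 Å MS, CH2Cl2 (0.01 M), −78 → −30 °C; Et3N quench at low temperature
Reagents that add atoms: TMSOTf, C[Si](C)(C)OS(=O)(=O)C(F)(F)F (only the triflate counter-ion of 16, 17 and 18; nothing in 19)
Why: Proposed new method: TMSOTf silylates a methoxy oxygen of 15 and expels TMSOMe to leave the dialkoxycarbenium ion 16, the styrene attacks it through C8' to give the para-benzyloxy-stabilised C7' cation 17, O9 adds to give the silyloxonium ion 18, and triflate takes the silyl group as TBSOTf, which ionises the next molecule of 15. The closest known reaction types are the Lewis acid addition of orthoformates to styrenes and allylsilanes and the Prins cyclisation of styrenyl alcohols with aldehydes that ends in capture by an internal oxygen; what has not been shown is a tethered formate-level cation combined with silyl ether termination. The lactol ether ring closes in a 5-exo-trig mode at the alkene (C8' inside the ring, C7' outside; the 6-endo alternative through C7' would leave an unstabilised secondary cation at C8'), and the tetrahydrofuran ring closes by five-membered capture of the exocyclic cation, 5-exo with respect to its quinoid C7'=C(aryl) bond. C8' is controlled by C8, because O9 can reach C7' only in the adduct that holds C7' and C9 cis on the new ring (a trans-fused bicyclo[3.3.0]octane is out of reach) while the other adduct should fall back to the well-stabilised 16; C7' follows from net anti addition of C9' and O9 to the E-alkene, which puts the aryl group on the convex face, the isomer also favoured if the benzylic ether re-ionises; C9' forms as an anomeric mixture that step 9 erases, and C7 and C8 are untouched. The styrene must win over C7–O heterolysis (loss of methyl formate), Friedel–Crafts attack by the C7 aryl ring, a 2-oxonia-Cope shift and O9-to-C9' orthoester exchange: it has a coplanar para oxygen donor whereas the 4-benzyloxy group of the C7 ring is twisted out of conjugation by its two neighbours, closure onto that arene would be 5-endo, the Cope shift would trade a dialkoxycarbenium ion for a less stabilised monoalkoxy one and give up styrene conjugation, and the bulky TBS group slows the exchange, which is reversible in any case. Low temperature, high dilution, a trace of hindered base and a precursor freed of 14 and methanol keep intermolecular formylation of the styrene and Brønsted acid chemistry out.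

Step 8
Reactants: 19 bicyclic methyl lactol ether
Product: 20 bicyclic lactol (7S,8R,7'S,8'S; anomeric mixture at C9')
Conditions: 1 M aq. HCl/THF (1:3), rt
Reagents that add atoms: water, O
Why: Acid-catalysed acetal hydrolysis of a furanoside-type methyl lactol ether, mild enough for the aryl benzyl ethers, and any reversible opening at C7' or epimerisation at C8' through the open hydroxy aldehyde returns to the cis-fused, exo-aryl lactol as the only closable and most stable form.

Step 9
Reactants: 20 bicyclic lactol
Product: 21 pentabenzyl lactone (3S,3aR,6S,6aS)-6-[3,4-bis(benzyloxy)phenyl]-3-[3,4,5-tris(benzyloxy)phenyl]tetrahydro-1H,3H-furo[3,4-c]furan-1-one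
Conditions: Ag2CO3 on Celite (excess), toluene, reflux
Reagents that add atoms: none
Why: Fétizon oxidation, a neutral heterogeneous oxidant that is selective for lactols, converts C9' into the lactone carbonyl without acid or base, so the benzylic ethers and the C8' centre are not put at risk.

Step 10
Reactants: 21 pentabenzyl lactone
Product: 22 target, (3S,3aR,6S,6aS)-6-(3,4-dihydroxyphenyl)-3-(3,4,5-trihydroxyphenyl)tetrahydro-1H,3H-furo[3,4-c]furan-1-one
Conditions: H2 (1 atm), 10% Pd/C, EtOAc/THF, rt, stopped when debenzylation is complete; filtration and evaporation under argon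
Reagents that add atoms: none
Why: Catalytic hydrogenolysis, in which the five unhindered primary aryl benzyl ethers are cleaved much faster than the two hindered secondary ring C–O bonds in an aprotic, acid-free medium at atmospheric pressure, and no stereocentre is involved.

Compound list
1 | 3,4-bis(benzyloxy)benzaldehyde | O=Cc1ccc(OCc2ccccc2)c(OCc2ccccc2)c1 | starting material
2 | (2-carboxyethyl)triphenylphosphonium bromide | OC(=O)CC[P+](c1ccccc1)(c1ccccc1)c1ccccc1.[Br-] | starting material
3 | sodium 3-(triphenylphosphoranylidene)propanoate (ylide carboxylate) | [Na+].[O-]C(=O)CC=P(c1ccccc1)(c1ccccc1)c1ccccc1 | intermediate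
4 | (E)-4-[3,4-bis(benzyloxy)phenyl]but-3-enoic acid | OC(=O)C/C=C/c1ccc(OCc2ccccc2)c(OCc2ccccc2)c1 | intermediate
5 | (S)-4-benzyl-2-oxazolidinone | O=C1OC[C@H](Cc2ccccc2)N1 | starting material
6 | mixed anhydride of 4 with pivalic acid | CC(C)(C)C(=O)OC(=O)C/C=C/c1ccc(OCc2ccccc2)c(OCc2ccccc2)c1 | intermediate
7 | (S)-4-benzyl-3-{(E)-4-[3,4-bis(benzyloxy)phenyl]but-3-enoyl}oxazolidin-2-one | O=C1OC[C@H](Cc2ccccc2)N1C(=O)C/C=C/c1ccc(OCc2ccccc2)c(OCc2ccccc2)c1 | intermediate
8 | 3,4,5-tris(benzyloxy)benzaldehyde | O=Cc1cc(OCc2ccccc2)c(OCc2ccccc2)c(OCc2ccccc2)c1 | starting material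
9 | Z(O)-dibutylboron dienolate of 7 | CCCCB(CCCC)O/C(=C\C=C\c1ccc(OCc2ccccc2)c(OCc2ccccc2)c1)N1C(=O)OC[C@@H]1Cc1ccccc1 | intermediate
10 | dibutylboron aldolate of 11 | CCCCB(CCCC)O[C@H](c1cc(OCc2ccccc2)c(OCc2ccccc2)c(OCc2ccccc2)c1)[C@@H](C(=O)N1C(=O)OC[C@@H]1Cc1ccccc1)/C=C/c1ccc(OCc2ccccc2)c(OCc2ccccc2)c1 | intermediate
11 | (4S)-4-benzyl-3-{(2S,3E)-4-[3,4-bis(benzyloxy)phenyl]-2-[(S)-hydroxy(3,4,5-tris(benzyloxy)phenyl)methyl]but-3-enoyl}oxazolidin-2-one | O[C@H](c1cc(OCc2ccccc2)c(OCc2ccccc2)c(OCc2ccccc2)c1)[C@@H](C(=O)N1C(=O)OC[C@@H]1Cc1ccccc1)/C=C/c1ccc(OCc2ccccc2)c(OCc2ccccc2)c1 | intermediate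
12 | (1S,2R,3E)-4-[3,4-bis(benzyloxy)phenyl]-2-(hydroxymethyl)-1-[3,4,5-tris(benzyloxy)phenyl]but-3-en-1-ol | O[C@H](c1cc(OCc2ccccc2)c(OCc2ccccc2)c(OCc2ccccc2)c1)[C@@H](CO)/C=C/c1ccc(OCc2ccccc2)c(OCc2ccccc2)c1 | intermediate
13 | C9 TBS ether of 12 (7S,8R; C7 hydroxyl free) | O[C@H](c1cc(OCc2ccccc2)c(OCc2ccccc2)c(OCc2ccccc2)c1)[C@@H](CO[Si](C)(C)C(C)(C)C)/C=C/c1ccc(OCc2ccccc2)c(OCc2ccccc2)c1 | intermediate
14 | trimethyl orthoformate | COC(OC)OC | starting material
15 | C7 dimethoxymethyl ether, C9 TBS ether of 12 (7S,8R; key-step precursor) | COC(OC)O[C@H](c1cc(OCc2ccccc2)c(OCc2ccccc2)c(OCc2ccccc2)c1)[C@@H](CO[Si](C)(C)C(C)(C)C)/C=C/c1ccc(OCc2ccccc2)c(OCc2ccccc2)c1 | intermediate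
16 | O7-bound methoxycarbenium (dialkoxycarbenium) triflate | CO[CH+]O[C@H](c1cc(OCc2ccccc2)c(OCc2ccccc2)c(OCc2ccccc2)c1)[C@@H](CO[Si](C)(C)C(C)(C)C)/C=C/c1ccc(OCc2ccccc2)c(OCc2ccccc2)c1.[O-]S(=O)(=O)C(F)(F)F | intermediate
17 | monocyclic lactol ether with exocyclic C7' benzylic cation (C7' and C9 cis), triflate | COC1O[C@H](c3cc(OCc4ccccc4)c(OCc4ccccc4)c(OCc4ccccc4)c3)[C@@H](CO[Si](C)(C)C(C)(C)C)[C@H]1[CH+]c3ccc(OCc4ccccc4)c(OCc4ccccc4)c3.[O-]S(=O)(=O)C(F)(F)F | intermediate
18 | bicyclic O9-silyloxonium triflate | COC1O[C@H](c3cc(OCc4ccccc4)c(OCc4ccccc4)c(OCc4ccccc4)c3)[C@H]2C[O+]([Si](C)(C)C(C)(C)C)[C@H](c3ccc(OCc4ccccc4)c(OCc4ccccc4)c3)[C@@H]12.[O-]S(=O)(=O)C(F)(F)F | intermediate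
19 | bicyclic methyl lactol ether (7S,8R,7'S,8'S; C9' anomeric mixture; key-step product) | COC1O[C@H](c3cc(OCc4ccccc4)c(OCc4ccccc4)c(OCc4ccccc4)c3)[C@H]2CO[C@H](c3ccc(OCc4ccccc4)c(OCc4ccccc4)c3)[C@@H]12 | intermediate
20 | bicyclic lactol (7S,8R,7'S,8'S; C9' anomeric mixture) | OC1O[C@H](c3cc(OCc4ccccc4)c(OCc4ccccc4)c(OCc4ccccc4)c3)[C@H]2CO[C@H](c3ccc(OCc4ccccc4)c(OCc4ccccc4)c3)[C@@H]12 | intermediate
21 | pentabenzyl lactone (3S,3aR,6S,6aS) | O=C1O[C@H](c3cc(OCc4ccccc4)c(OCc4ccccc4)c(OCc4ccccc4)c3)[C@H]2CO[C@H](c3ccc(OCc4ccccc4)c(OCc4ccccc4)c3)[C@@H]12 | intermediate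
22 | (3S,3aR,6S,6aS)-6-(3,4-dihydroxyphenyl)-3-(3,4,5-trihydroxyphenyl)tetrahydro-1H,3H-furo[3,4-c]furan-1-one | O=C1O[C@H](c2cc(O)c(O)c(O)c2)[C@H]2CO[C@H](c3ccc(O)c(O)c3)[C@@H]12 | target

Total step count: 10. Longest linear sequence: 10 steps (1 → 22).

Steps most likely to fail

Step 7.
- What may go wrong: the O7-bound cation may decay by heterolysis of the benzylic C7–O bond, with loss of the C7 configuration.
- The C7' cation of the unproductive C8' adduct may be drained by arylation or proton loss before it can revert.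
- The orthoformate carbon may simply migrate onto O9.
- Fallback (known chemistry only; sets out from 5 and 8, uses 1 later, returns at 21): the bicycle is built by the classical lactone-aldol and benzylic etherification sequence, in which C9' comes from an allyl group and C8'–C7' from an enolate addition.
- N-Acylation of 5 (n-BuLi, pent-4-enoyl chloride, THF, −78 °C) gives (S)-4-benzyl-3-(pent-4-enoyl)oxazolidin-2-one F1.
- An Evans boron aldol with 8 gives the syn adduct F2, with the same C7/C8 configuration as 11.
- TBSOTf/2,6-lutidine gives the C7 silyl ether F3, and LiBH4 gives the primary alcohol F4.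
- Lemieux–Johnson cleavage (OsO4 cat., NaIO4) of the terminal alkene gives the five-membered lactol F5, and Ag2CO3 on Celite gives the β-substituted γ-butyrolactone F6 (ring O9–C9–C8–C8'–C9').
- Its lithium enolate (LiN(SiMe3)2, THF, −78 °C) adds to 1 on the face opposite the C8 side chain to give the trans aldol lactone F7. This carries the correct 8'S centre and an inconsequential carbinol mixture at C7'.
- Bu4NF removes the silyl group, and the freed C7 alkoxide takes over the acyl group to give the translactonised hydroxy lactone F8.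
- Catalytic camphorsulfonic acid in CH2Cl2 ionises the para-benzyloxybenzylic alcohol, so that the C9 hydroxyl closes the tetrahydrofuran ring stereoconvergently on the convex face to give 21.

Step 6.
- What may go wrong: exchange at a hindered secondary alcohol may stall at equilibrium.
- The acid catalyst may start solvolysis at benzylic C7.
- The mixed orthoformate may hydrolyse on handling.
- Fallback (sets out from 13 and 14, returns at 15): the equilibrium is replaced by irreversible capture of a preformed cation under basic conditions, the classical route from dialkoxycarbenium salts to mixed orthoesters.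
- Compound 14 is treated with BF3·OEt2 in CH2Cl2 at −30 °C to precipitate dimethoxycarbenium tetrafluoroborate F9.
- F9 is added at −78 °C to 13 and i-Pr2NEt in CH2Cl2. O-alkylation in the presence of base gives 15 with no Brønsted acid present and no excess of 14 to remove.

Step 10.
- What may go wrong: once the phenols are free, hydrogenolysis may continue into the C7–O (benzylic lactone) and C7'–O (para-hydroxybenzylic ether) ring bonds.
- The polyphenol may also oxidise in air during work-up.
- Fallback (sets out from 21, returns at 22): reductive cleavage is replaced by Lewis acid dealkylation with a cation scavenger.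
- The conditions are BCl3 and pentamethylbenzene in CH2Cl2 at −78 °C followed by a methanol quench. This removes aryl benzyl ethers without hydrogen or metal.
- Compounds new to the route: none F0.

Further compounds
F1 | step 7 | (S)-4-benzyl-3-(pent-4-enoyl)oxazolidin-2-one | C=CCCC(=O)N1C(=O)OC[C@@H]1Cc1ccccc1
F2 | step 7 | (4S)-4-benzyl-3-{(2S)-2-[(S)-hydroxy(3,4,5-tris(benzyloxy)phenyl)methyl]pent-4-enoyl}oxazolidin-2-one | O[C@H](c1cc(OCc2ccccc2)c(OCc2ccccc2)c(OCc2ccccc2)c1)[C@@H](C(=O)N1C(=O)OC[C@@H]1Cc1ccccc1)CC=C
F3 | step 7 | C7 TBS ether of F2 | CC(C)(C)[Si](C)(C)O[C@H](c1cc(OCc2ccccc2)c(OCc2ccccc2)c(OCc2ccccc2)c1)[C@@H](C(=O)N1C(=O)OC[C@@H]1Cc1ccccc1)CC=C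
F4 | step 7 | (2R)-2-[(S)-(tert-butyldimethylsilyloxy)(3,4,5-tris(benzyloxy)phenyl)methyl]pent-4-en-1-ol | CC(C)(C)[Si](C)(C)O[C@H](c1cc(OCc2ccccc2)c(OCc2ccccc2)c(OCc2ccccc2)c1)[C@@H](CO)CC=C
F5 | step 7 | γ-lactol from cleavage of F4 (7S,8R; anomeric mixture) | CC(C)(C)[Si](C)(C)O[C@H](c1cc(OCc2ccccc2)c(OCc2ccccc2)c(OCc2ccccc2)c1)[C@H]1COC(O)C1
F6 | step 7 | β-[(S)-silyloxy(aryl)methyl]-γ-butyrolactone (7S,8R) | CC(C)(C)[Si](C)(C)O[C@H](c1cc(OCc2ccccc2)c(OCc2ccccc2)c(OCc2ccccc2)c1)[C@H]1COC(=O)C1
F7 | step 7 | trans α-[hydroxy(3,4-bis(benzyloxy)phenyl)methyl] lactone (7S,8R,8'S; C7' mixture) | CC(C)(C)[Si](C)(C)O[C@H](c1cc(OCc2ccccc2)c(OCc2ccccc2)c(OCc2ccccc2)c1)[C@H]1COC(=O)[C@@H]1C(O)c1ccc(OCc2ccccc2)c(OCc2ccccc2)c1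
F8 | step 7 | translactonised hydroxy lactone with free C9 hydroxyl (7S,8R,8'S; C7' mixture) | O=C1O[C@H](c3cc(OCc4ccccc4)c(OCc4ccccc4)c(OCc4ccccc4)c3)[C@@H](CO)[C@H]1C(O)c3ccc(OCc4ccccc4)c(OCc4ccccc4)c3
F9 | step 6 | dimethoxycarbenium tetrafluoroborate | CO[CH+]OC.F[B-](F)(F)F
F0 | step 10 | none | none
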